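**Numbering used throughout**

Target atoms: C1 is the quaternary carbinol, C7 its exocyclic CH2, C2 the carbinol next to C3 (the benzoate carbon), C4 and C5 the two CH2 groups, C6 the other carbinol; On is the oxygen on Cn.

Compounds: 1 dihydroxyacetone; 2 TBSCl; 3 bis-silyl ketone; 4 pent-4-enal; 5 syn-aldol; 6 benzoyl chloride; 7 aldol benzoate; 8 primary alcohol; 9 alkene dibenzoate; 10 ozonide (not isolated); 11 keto-aldehyde; 12 α-ketol; 13 silylated triol; 14 target.

## Analysis of the target

Compound 14 is a single cyclohexane ring with oxygen on five of its seven carbons: a tertiary carbinol C1 carrying a benzoyloxymethyl arm (C7), secondary carbinols C2 and C6 on either side of it, a secondary benzoate at C3, and a bare C4–C5 ethano segment. The four stereocentres C6, C1, C2 and C3 are contiguous (1S,2S,3R,6R). O1 is trans to both O2 and O6, and O2 is trans to O3, so O2 and O6 are cis to each other and all four ring oxygens can be equatorial in one chair with the C7 arm axial. The two benzoates sit beside three free hydroxyls, so base can move acyl groups (O3 to O2, O7 to O1 or O6). Any intermediate with a carbonyl β to a benzoate can eliminate, and a tertiary α-ketol can rearrange. The difficulty is the quaternary carbinol flanked by two trans-disposed secondary carbinols, together with benzoates on O3 and O7 only and no spare functionality on C4 and C5. The strategy rests on the C1–C6 bond: the tertiary carbinol is bonded directly to the C6 carbinol, and with C6 raised to a ketone this pair is an α-ketol, the product of adding a C6 acyl anion to a C1 ketone. Cutting there opens the ring to a seven-carbon chain whose only stereocentres, C2 and C3, form a syn-diol pattern that one aldol reaction can set.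

## Retrosynthetic reasoning

14 from 13. The last step frees O2 alone; no skeletal bond is cut. Keeping O2 as a silyl ether to the end prevents the C3 benzoate from migrating to it and keeps O2 from acting as a directing group in the reduction before. The forward step must remove a hindered secondary silyl ether without base.

13 from 12. The C6 carbinol is traced back to a ketone. This places the molecule at the α-ketol oxidation level that the ring closure delivers. The forward reduction must add hydride to the face of C6 that carries O1, so that O6 ends trans to O1; the free tertiary hydroxyl of 12 is the only one available to direct it.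

12 from 11. The C1–C6 bond is cut. This is the only ring bond whose formation creates the tertiary carbinol and the ring at once while leaving C2 and C3 to be set earlier on an open chain. The precursor 11 is a keto-aldehyde in which only the aldehyde can become an acyl-anion equivalent, so the crossed reaction is chemoselective by construction. The forward step must close the six-membered ring and choose the face of the C1 ketone so that O1 ends trans to O2; a chiral triazolium-derived carbene and the chair preference of the chain are to do this together.

11 from 9 (through 10). The aldehyde carbon C6 is derived from a terminal alkene by oxidative cleavage, with loss of one carbon. The alkene is inert in all earlier steps and is unmasked only when the sensitive keto-aldehyde is needed.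

9 from 8 from 7. The O7 benzoate is introduced by exchanging the primary silyl ether of 7 for a benzoyl group from 6. Placing both benzoates before the ring exists avoids any late differentiation of O7 and O3 from O1, O2 and O6. The forward step must cleave the primary silyl ether and leave the secondary one on O2.

7 from 5. The O3 benzoate is put on the one free hydroxyl of the aldol product, again from 6, so its position is fixed without any selectivity problem.

5 from 3 and 4. The C2–C3 bond is cut in an aldol sense. Ketone 3 supplies C7, C1 and C2 at the right oxidation level, and aldehyde 4 supplies C3 to C6 with the latent aldehyde. A primary amino acid catalyst is to set C2 and C3 together as the syn pair.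

3 from 1 and 2. Both hydroxyls of 1 are silylated, which gives a symmetrical donor with no regiochemical issue in the aldol.

## Alternatives that were turned down

Alternative 1: No skeletal bond is disconnected; the ring is taken intact from benzoic acid A1. In the forward key step, whole cells of a Ralstonia eutropha mutant expressing benzoate 1,2-dioxygenase dihydroxylate A1 at the ipso and ortho carbons to give (1S,2R)-1,2-dihydroxycyclohexa-3,5-diene-1-carboxylic acid A2.
- For it: one enzymatic step gives the ring, C7 (as the carboxyl) and the quaternary carbinol in enantiopure form. The quaternary carbon of A2 has the absolute configuration of C1 of 14 when its carbinol neighbour is read as C2.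
- Against it: the secondary hydroxyl of A2 is cis to the tertiary one, whereas 14 needs it trans, so an inversion next to a quaternary centre is required. One alkene of A2 must then become C3–OBz (trans to O2) and C4H2, and the other C5H2 and C6–OH (trans to O1). These are two regio- and stereoselective net hydrations with no directing element, and the acid must also be reduced to the CH2OBz arm.
- Comparison: this route is stronger on absolute control at C1 and on supply of the first intermediate. The chosen route puts every carbonyl where an oxygen is needed, carries no unsaturation to remove, and sets C2 and C3 with the right relative configuration in one step.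

Alternative 2: The C3–C4 bond is disconnected (sugar C1 to C6). In the forward key step a C3-branched sugar enol ether, methyl 2,4-di-O-benzyl-6-deoxy-3-C-(hydroxymethyl)-3,3′-O-isopropylidenehex-5-enopyranoside A3, is treated in aqueous organic solvent with a catalytic amount of mercury bis(trifluoroacetate) A4, Hg(OCOCF3)2, a divalent mercury salt. Hydration of the enol ether of A3, promoted by the mercury salt A4, releases an enolate that adds to the anomeric aldehyde and gives (5R,6S,9S,10S)-6,10-bis(benzyloxy)-9-hydroxy-2,2-dimethyl-1,3-dioxaspiro[4.5]decan-7-one A5.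
- For it: C1, C2 and C6 come from the chiral pool with no dependence on a catalyst's sense of induction, and the carbocyclisation is robust.
- Against it: A5 carries a ketone at C5 where 14 has CH2, so a deoxygenation is needed. Its C3 hydroxyl is cis to O2, so it must be inverted as it is benzoylated, on a β-hydroxy ketone that can eliminate. Benzyl and acetonide groups must be exchanged for benzoates on O3 and O7 only. Preparation of A3 is itself long, and the salt A4 brings toxic mercury into the route.
- Comparison: this route is stronger on predictability of the three pool-derived stereocentres. The chosen route is roughly half as long and never oxygenates C4 or C5.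

Alternative 3: Two bonds are disconnected, C5–C6 and C2–C3. In the forward key step a chiral secondary amino acid catalyst joins the ketone 2,2-dimethyl-1,3-dioxan-5-one A6 and the enal acrolein A7 by Michael addition and then intramolecular aldol closure, giving (1R,5S,6R)-6-hydroxy-3,3-dimethyl-2,4-dioxabicyclo[3.3.1]nonan-9-one A8.
- For it: two C–C bonds and the ring form in one step from two cheap achiral compounds, A6 and A7. A8 already has O2, O3 and O6 in the relative arrangement of 14 and C4–C5 saturated, and its only free hydroxyl is O3, so the benzoate goes on without selectivity. In step count to the ring this route is stronger than the chosen one.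
- Against it: the Michael stereocentre is epimerisable and the aldol closure is reversible, so the absolute sense depends on a dynamic resolution whose outcome cannot be predicted and would have to be screened; A7 also polymerises readily, and A6 can be alkylated by it a second time. The quaternary carbinol C1 must be made afterwards by intermolecular addition of a one-carbon nucleophile to the bridging ketone of A8. Its two faces differ only by an O–CMe2–O bridge against a CH2–CH2–CH(O) bridge, and the addition must come from the side of the dioxane bridge; no element secures this. After acetonide removal O7 must be benzoylated beside three free hydroxyls.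
- Comparison: the chosen route spends more linear steps but forms C1 intramolecularly under catalyst and chair control, with both benzoates already in place.

Key step: step 7

**Remarks on the chemistry assumed**

- Dihydroxyacetone is sold as its dimer, which reacts as the monomer under silylation; it is written as the monomer 1.
- The D-antipode of O-tert-butylthreonine is assigned to step 2 from the hydrogen-bonded (Z)-enamine model; the L-antipode should give the enantiomer of 5.
- The antipode of the triazolium salt in step 7 is chosen so that 12 is formed; the working model has the enol oxygen beside the N-aryl group, the chain beside the ring fusion, and attack opposite the indane. The enol geometry it assumes is not certain. Both antipodes of both catalysts are commercial.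

## Route

Step 1
Reactants: 1 1,3-dihydroxyacetone; 2 tert-butyldimethylsilyl chloride
Product: 3 1,3-bis[(tert-butyldimethylsilyl)oxy]propan-2-one
Conditions: TBSCl (2.2 equiv), imidazole (4 equiv), DMF, 0 °C to rt
Reagents that add atoms: tert-butyldimethylsilyl chloride (2), CC(C)(C)[Si](C)(C)Cl
Why: Imidazole-promoted O-silylation of both primary hydroxyls; the dimeric hemiketal form of 1 opens under the conditions, so the symmetrical ketone should result.

Step 2
Reactants: 3 1,3-bis[(tert-butyldimethylsilyl)oxy]propan-2-one; 4 pent-4-enal
Product: 5 (3S,4R)-1,3-bis[(tert-butyldimethylsilyl)oxy]-4-hydroxyoct-7-en-2-one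
Conditions: O-tert-butyl-D-threonine (20 mol %), NMP, H2O (3 vol %), 4 °C to rt; 3 in excess (2 equiv), 4 added slowly
Reagents that add atoms: none
Why: Primary-amine-catalysed direct syn-aldol reaction: the amino acid condenses with 3 to a (Z)-enamine held by an N–H···O hydrogen bond, and its carboxylic acid guides 4 to one face, which should set C3 and C4 of 5 (target C2 and C3) together as the syn (3S,4R) pair. The D-catalyst is the antipode expected to give this D-threo sense.

Step 3
Reactants: 5 (3S,4R)-1,3-bis[(tert-butyldimethylsilyl)oxy]-4-hydroxyoct-7-en-2-one; 6 benzoyl chloride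
Product: 7 (3S,4R)-1,3-bis[(tert-butyldimethylsilyl)oxy]-2-oxooct-7-en-4-yl benzoate
Conditions: BzCl (1.3 equiv), pyridine, DMAP (cat.), CH2Cl2, 0 °C
Reagents that add atoms: benzoyl chloride (6), O=C(Cl)c1ccccc1
Why: DMAP-catalysed acylation of the only free hydroxyl; no stereocentre is touched, and the weak base and low temperature should keep the β-benzoyloxy ketone from eliminating.

Step 4
Reactants: 7 (3S,4R)-1,3-bis[(tert-butyldimethylsilyl)oxy]-2-oxooct-7-en-4-yl benzoate
Product: 8 (3S,4R)-3-[(tert-butyldimethylsilyl)oxy]-1-hydroxy-2-oxooct-7-en-4-yl benzoate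
Conditions: HF·pyridine, pyridine, THF, 0 °C
Reagents that add atoms: none
Why: Selective desilylation: the primary silyl ether is cleaved faster than the secondary one for steric reasons, and the buffered acidic fluoride should neither move the benzoate nor enolise the ketone.

Step 5
Reactants: 8 (3S,4R)-3-[(tert-butyldimethylsilyl)oxy]-1-hydroxy-2-oxooct-7-en-4-yl benzoate; 6 benzoyl chloride
Product: 9 (3S,4R)-3-[(tert-butyldimethylsilyl)oxy]-2-oxooct-7-ene-1,4-diyl dibenzoate
Conditions: BzCl (1.2 equiv), pyridine, CH2Cl2, 0 °C
Reagents that add atoms: benzoyl chloride (6), O=C(Cl)c1ccccc1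
Why: Acylation of the unhindered primary α-ketol hydroxyl; this places the O7 benzoate before any other hydroxyl of the target exists.

Step 6
Reactants: 9 (3S,4R)-3-[(tert-butyldimethylsilyl)oxy]-2-oxooct-7-ene-1,4-diyl dibenzoate
Product: 11 (3S,4R)-3-[(tert-butyldimethylsilyl)oxy]-2,7-dioxoheptane-1,4-diyl dibenzoate, via trioxolane ozonide 10 (not isolated)
Conditions: O3, CH2Cl2, −78 °C; then PPh3, −78 °C to rt
Reagents that add atoms: ozone, O=[O+][O-]
Why: Ozonolysis with reductive work-up: cycloaddition and rearrangement give ozonide 10, which PPh3 reduces to the aldehyde; the electron-poor benzoate rings and the silyl ether are inert, and the neutral conditions spare the β-benzoyloxy ketone.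

Step 7
Reactants: 11 (3S,4R)-3-[(tert-butyldimethylsilyl)oxy]-2,7-dioxoheptane-1,4-diyl dibenzoate
Product: 12 [(1R,2S,3R)-3-(benzoyloxy)-2-[(tert-butyldimethylsilyl)oxy]-1-hydroxy-6-oxocyclohexyl]methyl benzoate
Conditions: cis-2-(pentafluorophenyl)-5a,10b-dihydro-4H,6H-indeno[2,1-b][1,2,4]triazolo[4,3-d][1,4]oxazin-2-ium tetrafluoroborate (20 mol %, matched antipode, chosen for (1R)-12), Et3N (20 mol %), toluene, rt, argon
Reagents that add atoms: none
Why: The free carbene adds to the C6 aldehyde of 11 and proton transfer gives the enaminol (Breslow intermediate), an acyl-anion equivalent that only the aldehyde can form, which makes the crossed reaction chemoselective. Its nucleophilic carbon attacks the C1 ketone, activated by two α-oxygen substituents, in a 6-exo-trig closure that forms C1–C6 and the carbocycle; collapse of the adduct releases the carbene and leaves the α-ketol. The closest known reaction type is the enantioselective intramolecular crossed aldehyde–ketone benzoin cyclisation under chiral bicyclic triazolylidene catalysis. The one new stereocentre, C1, is controlled by two elements meant to cooperate: the indane of the catalyst shields one face of the enaminol while the enol O–H hydrogen-bonds to the ketone oxygen and so fixes the orientation of the ketone. In addition, the chair-like transition state of the chain places O2 (anti to the forming bond), O3 and the ketone oxygen equatorial with the C7 arm axial, the arrangement that leads to O1 trans to O2. Besides this facial selectivity the step needs the C3 benzoate β to the ketone to survive and aldolisation to be suppressed; no more amine base than catalyst, the weakly basic N-pentafluorophenyl carbene and a non-polar solvent are chosen for this.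

Step 8
Reactants: 12 [(1R,2S,3R)-3-(benzoyloxy)-2-[(tert-butyldimethylsilyl)oxy]-1-hydroxy-6-oxocyclohexyl]methyl benzoate
Product: 13 [(1S,2S,3R,6R)-3-(benzoyloxy)-2-[(tert-butyldimethylsilyl)oxy]-1,6-dihydroxycyclohexyl]methyl benzoate
Conditions: Me4NBH(OAc)3 (5 equiv), MeCN/AcOH (1:1), −20 °C to 0 °C
Reagents that add atoms: none
Why: Hydroxyl-directed (Evans–Saksena-type) reduction: the tertiary C1 hydroxyl exchanges an acetate on boron and the alkoxyborohydride delivers hydride to the face of C6 that carries O1, so the new hydroxyl should end trans to O1 (6R). O2 stays silylated so that it cannot direct hydride to the opposite face, and axial attack on the chair with the C7 arm axial leads to the same equatorial alcohol.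

Step 9
Reactants: 13 [(1S,2S,3R,6R)-3-(benzoyloxy)-2-[(tert-butyldimethylsilyl)oxy]-1,6-dihydroxycyclohexyl]methyl benzoate
Product: 14 [(1S,2S,3R,6R)-3-(benzoyloxy)-1,2,6-trihydroxycyclohexyl]methyl benzoate
Conditions: HF·pyridine, THF, 0 °C to rt
Reagents that add atoms: none
Why: Fluoride-mediated desilylation under acidic conditions; without base the C3 and C7 benzoates should stay in place and no stereocentre is affected.

## Compound list

1 | 1,3-dihydroxyacetone | OCC(=O)CO | starting material
2 | tert-butyldimethylsilyl chloride | CC(C)(C)[Si](C)(C)Cl | starting material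
3 | 1,3-bis[(tert-butyldimethylsilyl)oxy]propan-2-one | CC(C)(C)[Si](C)(C)OCC(=O)CO[Si](C)(C)C(C)(C)C | intermediate
4 | pent-4-enal | C=CCCC=O | starting material
5 | (3S,4R)-1,3-bis[(tert-butyldimethylsilyl)oxy]-4-hydroxyoct-7-en-2-one | C=CCC[C@@H](O)[C@H](O[Si](C)(C)C(C)(C)C)C(=O)CO[Si](C)(C)C(C)(C)C | intermediate
6 | benzoyl chloride | O=C(Cl)c1ccccc1 | starting material
7 | (3S,4R)-1,3-bis[(tert-butyldimethylsilyl)oxy]-2-oxooct-7-en-4-yl benzoate | C=CCC[C@@H](OC(=O)c1ccccc1)[C@H](O[Si](C)(C)C(C)(C)C)C(=O)CO[Si](C)(C)C(C)(C)C | intermediate
8 | (3S,4R)-3-[(tert-butyldimethylsilyl)oxy]-1-hydroxy-2-oxooct-7-en-4-yl benzoate | C=CCC[C@@H](OC(=O)c1ccccc1)[C@H](O[Si](C)(C)C(C)(C)C)C(=O)CO | intermediate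
9 | (3S,4R)-3-[(tert-butyldimethylsilyl)oxy]-2-oxooct-7-ene-1,4-diyl dibenzoate | C=CCC[C@@H](OC(=O)c1ccccc1)[C@H](O[Si](C)(C)C(C)(C)C)C(=O)COC(=O)c1ccccc1 | intermediate
10 | (3S,4R)-3-[(tert-butyldimethylsilyl)oxy]-2-oxo-6-(1,2,4-trioxolan-3-yl)hexane-1,4-diyl dibenzoate (ozonide, both epimers at the trioxolane carbon, not isolated) | C1(OCOO1)CC[C@@H](OC(=O)c2ccccc2)[C@H](O[Si](C)(C)C(C)(C)C)C(=O)COC(=O)c2ccccc2 | intermediate
11 | (3S,4R)-3-[(tert-butyldimethylsilyl)oxy]-2,7-dioxoheptane-1,4-diyl dibenzoate | O=CCC[C@@H](OC(=O)c1ccccc1)[C@H](O[Si](C)(C)C(C)(C)C)C(=O)COC(=O)c1ccccc1 | intermediate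
12 | [(1R,2S,3R)-3-(benzoyloxy)-2-[(tert-butyldimethylsilyl)oxy]-1-hydroxy-6-oxocyclohexyl]methyl benzoate | O=C(OC[C@]1(O)C(=O)CC[C@@H](OC(=O)c2ccccc2)[C@@H]1O[Si](C)(C)C(C)(C)C)c1ccccc1 | intermediate
13 | [(1S,2S,3R,6R)-3-(benzoyloxy)-2-[(tert-butyldimethylsilyl)oxy]-1,6-dihydroxycyclohexyl]methyl benzoate | O=C(OC[C@]1(O)[C@H](O)CC[C@@H](OC(=O)c2ccccc2)[C@@H]1O[Si](C)(C)C(C)(C)C)c1ccccc1 | intermediate
14 | [(1S,2S,3R,6R)-3-(benzoyloxy)-1,2,6-trihydroxycyclohexyl]methyl benzoate | O=C(OC[C@]1(O)[C@H](O)CC[C@@H](OC(=O)c2ccccc2)[C@@H]1O)c1ccccc1 | target

## Step count and risk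

Total step count: 9. Longest linear sequence: 9 steps (from 1 to 14).

Step 7 (key step). Two processes may spoil it. The first is base-induced loss of the C3 benzoate from 11, by enolisation of the C1 ketone toward C2 and β-elimination, or aldolisation of the keto-aldehyde, before the carbene-bound acyl anion closes the ring. The second is poor facial selectivity at C1 if the catalyst antipode and the chair preference of the chain oppose each other; the matched antipode is chosen by trial, so both antipodes would be tested on small scale, which is a change of conditions only. The fallback forms the same C1–C6 bond as an alkene and sets C1 by osmylation. It sets out from 9. The ketone is methylenated with the non-basic titanium methylidene reagent Cp2Ti(μ-Cl)(μ-CH2)AlMe2 (THF, −40 °C), which should react faster with the ketone than with the benzoates, to give (3R,4R)-3-[(tert-butyldimethylsilyl)oxy]-2-methylideneoct-7-ene-1,4-diyl dibenzoate F1. Ring-closing metathesis with the second-generation Grubbs catalyst RuCl2(=CHPh)(PCy3)(H2IMes) then gives [(5R,6R)-5-(benzoyloxy)-6-[(tert-butyldimethylsilyl)oxy]cyclohex-1-en-1-yl]methyl benzoate F2. Dihydroxylation with catalytic OsO4 and N-methylmorpholine N-oxide should occur on the face anti to the allylic silyloxy group and give [(1S,2S,3R,6S)-3-(benzoyloxy)-2-[(tert-butyldimethylsilyl)oxy]-1,6-dihydroxycyclohexyl]methyl benzoate F3, with O1 trans to O2. Oxidation of its secondary hydroxyl (SO3·pyridine, DMSO, i-Pr2NEt) comes back to the route at 12.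

Step 2. Self-condensation of the unbranched, enolisable aldehyde 4 through its own enamine may outrun the cross-aldol reaction and erode the syn/anti ratio and the enantiomeric purity. The fallback is an auxiliary-controlled glycolate aldol that sets out from 4 and comes back at 9. Commercial (tert-butyldimethylsilyloxy)acetic acid is activated with pivaloyl chloride and Et3N to give the mixed anhydride [(tert-butyldimethylsilyl)oxy]acetic pivalic anhydride F4, which acylates (S)-4-benzyloxazolidin-2-one (LiCl, THF) to give (S)-4-benzyl-3-{[(tert-butyldimethylsilyl)oxy]acetyl}oxazolidin-2-one F5. Its (Z)-boron enolate (Bu2BOTf, Et3N, CH2Cl2, −78 °C) adds to 4 to give the Evans syn adduct (S)-4-benzyl-3-[(2S,3R)-2-[(tert-butyldimethylsilyl)oxy]-3-hydroxyhept-6-enoyl]oxazolidin-2-one F6. Benzoylation gives (S)-4-benzyl-3-[(2S,3R)-3-(benzoyloxy)-2-[(tert-butyldimethylsilyl)oxy]hept-6-enoyl]oxazolidin-2-one F7, and LiOH/H2O2 at 0 °C, which attacks the exocyclic imide carbonyl in preference to the benzoate, removes the auxiliary to give (2S,3R)-3-(benzoyloxy)-2-[(tert-butyldimethylsilyl)oxy]hept-6-enoic acid F8. Ethyl chloroformate and Et3N convert it into (2S,3R)-3-(benzoyloxy)-2-[(tert-butyldimethylsilyl)oxy]hept-6-enoic ethyl carbonic anhydride F9, which is treated with diazomethane to give (3S,4R)-3-[(tert-butyldimethylsilyl)oxy]-1-diazo-2-oxooct-7-en-4-yl benzoate F10. Insertion of its carbenoid into the O–H bond of benzoic acid A1, used in excess with catalytic dirhodium tetraacetate Rh2(OAc)4, gives 9 and bypasses steps 3 to 5.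

Step 4. Both silyl ethers may be lost, or the secondary silyl group may migrate, because each is activated by the adjacent ketone. The fallback replaces silyl-ether selectivity by acylation selectivity and sets out from 7. Excess HF·pyridine removes both silyl groups to give (3S,4R)-1,3-dihydroxy-2-oxooct-7-en-4-yl benzoate F11. Benzoylation of the primary hydroxyl alone (BzCl, 2,4,6-collidine, CH2Cl2, −78 °C) gives (3S,4R)-3-hydroxy-2-oxooct-7-ene-1,4-diyl dibenzoate F12. Silylation of the remaining secondary hydroxyl with TBSOTf and 2,6-lutidine at −78 °C comes back to the route at 9.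

Step 8. If the hindered tertiary hydroxyl binds boron slowly, undirected background reduction may lower the facial selectivity, and prolonged exposure to acid may trigger α-ketol rearrangement. The fallback changes the control element from substrate direction to catalyst control. From 12, Corey–Bakshi–Shibata reduction with (S)-1-methyl-3,3-diphenyltetrahydro-1H,3H-pyrrolo[1,2-c][1,3,2]oxazaborole and BH3·SMe2 in THF at −20 °C, with one extra equivalent of borane for the free hydroxyl, treats the quaternary C1 side as the large group and should give the (6R)-alcohol 13 directly; no new compound is formed on the way.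

## Further compounds

F1 | step 7 | (3R,4R)-3-[(tert-butyldimethylsilyl)oxy]-2-methylideneoct-7-ene-1,4-diyl dibenzoate | C=CCC[C@@H](OC(=O)c1ccccc1)[C@H](O[Si](C)(C)C(C)(C)C)C(=C)COC(=O)c1ccccc1
F2 | step 7 | [(5R,6R)-5-(benzoyloxy)-6-[(tert-butyldimethylsilyl)oxy]cyclohex-1-en-1-yl]methyl benzoate | O=C(OCC1=CCC[C@@H](OC(=O)c2ccccc2)[C@@H]1O[Si](C)(C)C(C)(C)C)c1ccccc1
F3 | step 7 | [(1S,2S,3R,6S)-3-(benzoyloxy)-2-[(tert-butyldimethylsilyl)oxy]-1,6-dihydroxycyclohexyl]methyl benzoate | O=C(OC[C@]1(O)[C@@H](O)CC[C@@H](OC(=O)c2ccccc2)[C@@H]1O[Si](C)(C)C(C)(C)C)c1ccccc1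
F4 | step 2 | [(tert-butyldimethylsilyl)oxy]acetic pivalic anhydride | CC(C)(C)C(=O)OC(=O)CO[Si](C)(C)C(C)(C)C
F5 | step 2 | (S)-4-benzyl-3-{[(tert-butyldimethylsilyl)oxy]acetyl}oxazolidin-2-one | O=C(CO[Si](C)(C)C(C)(C)C)N1C(=O)OC[C@@H]1Cc1ccccc1
F6 | step 2 | (S)-4-benzyl-3-[(2S,3R)-2-[(tert-butyldimethylsilyl)oxy]-3-hydroxyhept-6-enoyl]oxazolidin-2-one | C=CCC[C@@H](O)[C@H](O[Si](C)(C)C(C)(C)C)C(=O)N1C(=O)OC[C@@H]1Cc1ccccc1
F7 | step 2 | (S)-4-benzyl-3-[(2S,3R)-3-(benzoyloxy)-2-[(tert-butyldimethylsilyl)oxy]hept-6-enoyl]oxazolidin-2-one | C=CCC[C@@H](OC(=O)c1ccccc1)[C@H](O[Si](C)(C)C(C)(C)C)C(=O)N1C(=O)OC[C@@H]1Cc1ccccc1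
F8 | step 2 | (2S,3R)-3-(benzoyloxy)-2-[(tert-butyldimethylsilyl)oxy]hept-6-enoic acid | C=CCC[C@@H](OC(=O)c1ccccc1)[C@H](O[Si](C)(C)C(C)(C)C)C(=O)O
F9 | step 2 | (2S,3R)-3-(benzoyloxy)-2-[(tert-butyldimethylsilyl)oxy]hept-6-enoic ethyl carbonic anhydride | C=CCC[C@@H](OC(=O)c1ccccc1)[C@H](O[Si](C)(C)C(C)(C)C)C(=O)OC(=O)OCC
F10 | step 2 | (3S,4R)-3-[(tert-butyldimethylsilyl)oxy]-1-diazo-2-oxooct-7-en-4-yl benzoate | C=CCC[C@@H](OC(=O)c1ccccc1)[C@H](O[Si](C)(C)C(C)(C)C)C(=O)C=[N+]=[N-]
F11 | step 4 | (3S,4R)-1,3-dihydroxy-2-oxooct-7-en-4-yl benzoate | C=CCC[C@@H](OC(=O)c1ccccc1)[C@H](O)C(=O)CO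
F12 | step 4 | (3S,4R)-3-hydroxy-2-oxooct-7-ene-1,4-diyl dibenzoate | C=CCC[C@@H](OC(=O)c1ccccc1)[C@H](O)C(=O)COC(=O)c1ccccc1
F0 | step 8 | none | none
A1 | alternative 1 | benzoic acid | OC(=O)c1ccccc1
A2 | alternative 1 | (1S,2R)-1,2-dihydroxycyclohexa-3,5-diene-1-carboxylic acid | OC(=O)[C@]1(O)C=CC=C[C@H]1O
A3 | alternative 2 | methyl 2,4-di-O-benzyl-6-deoxy-3-C-(hydroxymethyl)-3,3′-O-isopropylidenehex-5-enopyranoside | CC1(C)OC[C@]2(O1)[C@H](OCc3ccccc3)C(=C)OC(OC)[C@@H]2OCc2ccccc2
A4 | alternative 2 | mercury bis(trifluoroacetate), Hg(OCOCF3)2 | [Hg+2].[O-]C(=O)C(F)(F)F.[O-]C(=O)C(F)(F)F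
A5 | alternative 2 | (5R,6S,9S,10S)-6,10-bis(benzyloxy)-9-hydroxy-2,2-dimethyl-1,3-dioxaspiro[4.5]decan-7-one | CC1(C)OC[C@]2(O1)[C@H](OCc3ccccc3)C(=O)C[C@H](O)[C@@H]2OCc2ccccc2
A6 | alternative 3 | 2,2-dimethyl-1,3-dioxan-5-one | CC1(C)OCC(=O)CO1
A7 | alternative 3 | acrolein | C=CC=O
A8 | alternative 3 | (1R,5S,6R)-6-hydroxy-3,3-dimethyl-2,4-dioxabicyclo[3.3.1]nonan-9-one | O=C1[C@H]2CC[C@@H](O)[C@@H]1OC(C)(C)O2
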